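**Retrosynthetic overview**
- Last bond made: the 5-O–CH3 bond, by methylating a chelated 5-hydroxyflavone.
- Key disconnection: O1–C8a. The enol oxygen of a 1,3-diketone attacks the ring C–H carbon of an acylquinone monoketal. The monoketal comes from oxidative dearomatisation of a 2-hydroxy-4,5-dimethoxyphenyl ketone. Loss of MeOH rearomatises the ring, so the old OH becomes 5-OH and the old 4,5-OMe groups become 7,8-OMe.
- C2–C3: crossed Claisen condensation of 2'-hydroxy-4',5'-dimethoxyacetophenone with methyl 2,3,4,5-tetramethoxybenzoate.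
- The ester comes from 1,2,3,4-tetramethoxybenzene by directed ortho-metalation and methoxycarbonylation.
- Ring order: rings A and B are bought. The pyranone (ring C) is the only ring formed, in the final step.

Assumption: the target has no stereocentre (it is achiral), so no stereocontrol is needed; 1 and 4 are taken as inexpensive catalogue chemicals.

**Step 1**
Reactants: 1 1,2,3,4-tetramethoxybenzene
Product: 3 methyl 2,3,4,5-tetramethoxybenzoate, via aryllithium 2 (not isolated)
Conditions: n-BuLi (1.1 equiv), TMEDA (1.1 equiv), THF, 0 °C to rt, 2 h; cannulate into ClCO2Me (3 equiv), THF, −78 °C to rt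
Reagents that add atoms: methyl chloroformate, COC(=O)Cl
Why: Directed ortho-metalation: the two ring C–H positions of 1 are equivalent and each is ortho to a methoxy group, so a single aryllithium forms, and inverse addition into excess chloroformate (nucleophilic acyl substitution) stops at the ester; no stereocentre is formed.

**Step 2**
Reactants: 3 methyl 2,3,4,5-tetramethoxybenzoate; 4 1-(2-hydroxy-4,5-dimethoxyphenyl)ethan-1-one
Product: 6 1-(2-hydroxy-4,5-dimethoxyphenyl)-3-(2,3,4,5-tetramethoxyphenyl)propane-1,3-dione, via dilithio dianion 5 (not isolated)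
Conditions: 4, LiHMDS (3.3 equiv), THF, −78 to −10 °C, 1 h; 3 (1.1 equiv), −78 °C to rt then 40 °C, 12 h; 1 M HCl, 0 °C, to pH 5
Reagents that add atoms: none
Why: Crossed Claisen condensation: 3 cannot enolise, the phenoxide/enolate dianion of 4 is acylated at carbon, the extra base removes the product as its stabilised diketonate, and the cold pH 5 quench avoids acid cyclodehydration to the unwanted 6,7-dimethoxyflavone; no stereocentre is formed.

**Step 3**
Reactants: 6 1-(2-hydroxy-4,5-dimethoxyphenyl)-3-(2,3,4,5-tetramethoxyphenyl)propane-1,3-dione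
Product: 10 5,7,8-trimethoxy-2-(2,3,4,5-tetramethoxyphenyl)-4H-chromen-4-one, via acylquinone monoketal 7 (not isolated), via dihydrochromenone ketal 8 (not isolated), via 5-hydroxyflavone 9 (not isolated)
Conditions: PhI(OAc)2 (1.0–1.05 equiv), MeOH–CH2Cl2 4:1, 0 °C, 20 min; evaporate; PPTS (10 mol %), CH2Cl2, rt, 2 h; evaporate; MeI (4 equiv), K2CO3 (5 equiv), DMF, 40 °C, 12 h
Reagents that add atoms: methanol, CO (supplies one ketal OMe of 7; one of the two ketal OMe groups leaves again); iodomethane, CI
Why: Proposed new method: a dearomatise–cyclise–rearomatise annulation that closes the pyranone by forming O1–C8a at an unfunctionalised aryl C–H; PhI(OAc)2/MeOH oxidises only the free para-methoxyphenol of ring A (ring B is fully etherified and inert) to acylquinone monoketal 7, whose former C6'–H carbon is now the β-carbon of an alkylidene-1,3-dicarbonyl and the only electrophilic site the diketone enol oxygen can reach through a six-membered transition state (conjugate addition or, equivalently, oxa-6π closure), giving 8; acid-catalysed loss of one ketal methanol then rearomatises irreversibly to 9, with the old phenol as 5-OH and the old 4',5'-OMe groups as 7,8-OMe, and because the sequence is staged the oxidant is spent before the oxidisable phenol 9 appears and bulk methanol is removed before the ring closure; Williamson O-methylation of the crude chelated 5-OH gives 10 and also carries any 5,8-diol formed by ketal hydrolysis on to the same product; the closest known reaction types are the hypervalent-iodine oxidation of 4-methoxyphenols to quinone monoketals and the addition–elimination of heteronucleophiles to quinone monoketals and 2-acylquinones, neither of which has been used with a 1,3-diketone enol oxygen to build a flavone; the C8a stereocentre of 8 is racemic and is destroyed on aromatisation.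

**Compound list**
1 | 1,2,3,4-tetramethoxybenzene | COc1ccc(OC)c(OC)c1OC | starting material
2 | (2,3,4,5-tetramethoxyphenyl)lithium | [Li]c1cc(OC)c(OC)c(OC)c1OC | intermediate
3 | methyl 2,3,4,5-tetramethoxybenzoate | COC(=O)c1cc(OC)c(OC)c(OC)c1OC | intermediate
4 | 1-(2-hydroxy-4,5-dimethoxyphenyl)ethan-1-one | CC(=O)c1cc(OC)c(OC)cc1O | starting material
5 | dilithium phenoxide/enolate dianion of 4 | [Li]OC(=C)c1cc(OC)c(OC)cc1O[Li] | intermediate
6 | 1-(2-hydroxy-4,5-dimethoxyphenyl)-3-(2,3,4,5-tetramethoxyphenyl)propane-1,3-dione (drawn as the diketo form, largely enolised) | COc1cc(O)c(cc1OC)C(=O)CC(=O)c1cc(OC)c(OC)c(OC)c1OC | intermediate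
7 | 1-(3,3,4-trimethoxy-6-oxocyclohexa-1,4-dien-1-yl)-3-(2,3,4,5-tetramethoxyphenyl)propane-1,3-dione | O=C1C=C(OC)C(OC)(OC)C=C1C(=O)CC(=O)c1cc(OC)c(OC)c(OC)c1OC | intermediate
8 | (±)-5-hydroxy-7,8,8-trimethoxy-2-(2,3,4,5-tetramethoxyphenyl)-8,8a-dihydro-4H-chromen-4-one | COC1=CC(O)=C2C(=O)C=C(c3cc(OC)c(OC)c(OC)c3OC)OC2C1(OC)OC | intermediate
9 | 5-hydroxy-7,8-dimethoxy-2-(2,3,4,5-tetramethoxyphenyl)-4H-chromen-4-one | COc1cc(-c2cc(=O)c3c(O)cc(OC)c(OC)c3o2)c(OC)c(OC)c1OC | intermediate
10 | 5,7,8-trimethoxy-2-(2,3,4,5-tetramethoxyphenyl)-4H-chromen-4-one (achiral) | COc1cc(-c2cc(=O)c3c(OC)cc(OC)c(OC)c3o2)c(OC)c(OC)c1OC | target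

**Total step count:** 3
**Longest linear sequence:** 3 (1 → 3 → 6 → 10)

**Steps most likely to fail**

1. **Step 3 (the new step).**
   - Risks: methanol or acetate may add to 7 instead of the enol oxygen. PhI(OAc)2 may attack the diketone carbon. Phenol 9 may be over-oxidised if it forms while oxidant is still present.
   - Fallback: this uses known chemistry only, and the ring oxygen is bought in as a phenol instead of being made at a C–H. It sets out from 3 and comes back at 10. Commercial 1,2,3,5-tetramethoxybenzene is acetylated with AcCl/AlCl3 (Friedel–Crafts) to 1-(2,3,4,6-tetramethoxyphenyl)ethan-1-one F1. In the same flask F1 loses the flanked ortho-methyl by chelation-controlled AlCl3 cleavage, giving 1-(2-hydroxy-3,4,6-trimethoxyphenyl)ethan-1-one F2. LiHMDS Claisen condensation of F2 with 3 gives 1-(2-hydroxy-3,4,6-trimethoxyphenyl)-3-(2,3,4,5-tetramethoxyphenyl)propane-1,3-dione F3. Catalytic H2SO4 in AcOH at 100 °C (classical cyclodehydration) then gives 10.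

2. **Step 2.**
   - Risks: the electron-rich, ortho-substituted ester may be sluggish toward the dianion. The product may also cyclise on work-up.
   - Fallback: an intramolecular acyl transfer replaces the intermolecular Claisen. It sets out from 3 (together with 4) and comes back at 6. LiOH saponification gives 2,3,4,5-tetramethoxybenzoic acid F4. Oxalyl chloride with catalytic DMF gives 2,3,4,5-tetramethoxybenzoyl chloride F5. Pyridine-mediated O-acylation of 4 gives 2-acetyl-4,5-dimethoxyphenyl 2,3,4,5-tetramethoxybenzoate F6. KOH in pyridine at 50 °C (Baker–Venkataraman rearrangement) then delivers 6.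

3. **Step 1.**
   - Risks: lithiation may be incomplete. The aryllithium may add twice to give the benzophenone.
   - Fallback: electrophilic substitution replaces the anionic route. It sets out from 1 and comes back at 3. Vilsmeier–Haack formylation (POCl3, DMF, 80 °C) gives 2,3,4,5-tetramethoxybenzaldehyde F7. Oxidative esterification with I2/KOH in MeOH at 0 °C converts F7 into 3.

**Further compounds**
F1 | step 3 | 1-(2,3,4,6-tetramethoxyphenyl)ethan-1-one | CC(=O)c1c(OC)cc(OC)c(OC)c1OC
F2 | step 3 | 1-(2-hydroxy-3,4,6-trimethoxyphenyl)ethan-1-one | CC(=O)c1c(O)c(OC)c(OC)cc1OC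
F3 | step 3 | 1-(2-hydroxy-3,4,6-trimethoxyphenyl)-3-(2,3,4,5-tetramethoxyphenyl)propane-1,3-dione | COc1cc(OC)c(C(=O)CC(=O)c2cc(OC)c(OC)c(OC)c2OC)c(O)c1OC
F4 | step 2 | 2,3,4,5-tetramethoxybenzoic acid | COc1cc(C(=O)O)c(OC)c(OC)c1OC
F5 | step 2 | 2,3,4,5-tetramethoxybenzoyl chloride | COc1cc(C(=O)Cl)c(OC)c(OC)c1OC
F6 | step 2 | 2-acetyl-4,5-dimethoxyphenyl 2,3,4,5-tetramethoxybenzoate | CC(=O)c1cc(OC)c(OC)cc1OC(=O)c1cc(OC)c(OC)c(OC)c1OC
F7 | step 1 | 2,3,4,5-tetramethoxybenzaldehyde | COc1cc(C=O)c(OC)c(OC)c1OC
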